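(Readings and results stem from a simulated flask for an exercise, noise included.)

The question was how much Z stands after 20 min in three flasks that differ in temperature, and whether Z outweighs D there.

| flask | E | J | temperature | remark | time |
|---|---|---|---|---|---|
| north-west | 0.10 M | 1.3 equiv | −5 °C | run made earlier |  |
| west | 0.40 M | 1.3 equiv | 8 °C | run made earlier |  |
| south-west | 0.20 M | 2.6 equiv | −5 °C | run made earlier |  |
| cedar | 0.20 M | 1.30 equiv | 0 °C |  | 20 min |
| ash | 0.20 M | 1.30 equiv | 8 °C |  | 20 min |
| larch | 0.20 M | 1.30 equiv | 16 °C |  | 20 min |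

| run | time / min | Z / % | E / % |
|---|---|---|---|
| north-west | 1.33 | 0.9 | 84.6 |
| north-west | 4.00 | 1.0 | 65.5 |
| north-west | 8.00 | 1.3 | 46.9 |
| north-west | 10.0 | 2.7 | 42.3 |
| north-west | 15.0 | 6.0 | 34.6 |
| north-west | 20.0 | 10.8 | 30.8 |
| west | 3.00 | 12.0 | 47.4 |
| west | 6.00 | 30.9 | 38.7 |
| west | 10.0 | 41.2 | 33.0 |
| west | 12.0 | 42.5 | 26.9 |
| west | 15.0 | 45.3 | 27.7 |
| west | 20.0 | 46.4 | 23.3 |
| south-west | 1.50 | 0 | 81.6 |
| south-west | 3.00 | 0.8 | 71.1 |
| south-west | 6.00 | 3.8 | 53.6 |
| south-west | 10.0 | 8.3 | 40.2 |
| south-west | 20.0 | 28.6 | 26.6 |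

(scatter of a reading: 1 percentage point)

- which of the two there is more of at the end, counted by the E in each, cedar (D / Z)
- which of the two there is more of at the end, counted by the E in each, ash (D / Z)
- which of the two there is more of at the end, counted by the E in each, larch (D / Z)
- Z at the end, in percent of the E charged, cedar
- Z at the end, in percent of the E charged, ash
- Z at the end, in percent of the E charged, larch

- percentages count the E that a species holds: one D counts as two
- what may be going on: E <-> L; J -> G; L + G <-> Z; 2 L -> D

Had the west run, at ash's temperature, stopped moving? Its Z rose 1.1 percentage points between its last two readings against a scatter of 1 point, so I read its last reading as a balance.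

What constant does that balance give? By my own choice I counted what was not in Z as one unbound pool (E, L and any D together, although the readings give E apart and leave L and D unread), and the J charge less Z as free G. West gave 2.59 L mol⁻¹ for my pairing constant, Z divided by the unbound pool and by free G, each as a concentration, an apparent equilibrium constant.

What does that give in ash? Solving the same balance at ash's charge gave a balance figure of 33.4 % Z. Ash has half of west's concentrations and twice the time of the west reading that already held 88.8 % of west's last Z, so I expected ash close to that figure. The constant belongs to 8 °C, so I used it on ash and made no number for cedar or larch.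

The forecast put Z at 23 % (15 % to 31 %) in cedar with D ahead, 38 % (29 % to 46 %) in ash with Z ahead, and 47 % (37 % to 57 %) in larch with Z ahead, saying “Larch should sit near a plateau of about 47%”. Its ash figure stands above my balance figure.

    E ⇌ L (K = 1.50, k = 0.00390 s⁻¹, Ea = 70.0 kJ mol⁻¹, ΔH = −33.0 kJ mol⁻¹)
    J → G (k = 0.00260 s⁻¹, Ea = 79.0 kJ mol⁻¹)
    L + G ⇌ Z (K = 9.00 L mol⁻¹, k = 0.00440 L mol⁻¹ s⁻¹, Ea = 68.0 kJ mol⁻¹, ΔH = −34.0 kJ mol⁻¹)
    2 L → D (k = 2.10 × 10⁻⁴ L mol⁻¹ s⁻¹, Ea = 57.0 kJ mol⁻¹)
    (constants at 0 °C)

Ash gave 33.7 % Z against my balance figure of 33.4 %, with D at 2.58 %. Cedar gave 28.7 % Z and 1.91 % D, so Z led there, against the forecast. Larch gave 24.2 % Z, less than ash and 23 points under the forecast. The neighbouring flask is ash with E at 0.080 M, the equivalents of J held. My pairing constant of 2.59 L mol⁻¹ put its balance figure at 18.7 %, and that flask gave 18.6 %.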